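**Plan**

1. Enabling feature: in unit B, quaternary C4 (bearing C15H2–O) and quaternary C10 sit 1,3 on ring A, C15 is cis to the ring B carbon C9, and C9 carries the one-carbon C11. C11 can therefore serve for a time as a lactone carbonyl tying O–C15 to a C9≡C8 dienophile.
2. Retrosynthetic cuts, in order: the C15–O ester between the halves; in each half the C11–O ether and the C9–H/C8=C12 pair (back to a C8=C9 alkene with a C12 formate); both decalins to one trans-decalin hydroxy ester; that one at C9–C10 and C7–C8 (Diels–Alder) and at the O–C11 lactone bond.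
3. Forward: ring A from ethyl 2-oxocyclohexanecarboxylate, then the dienyl ynoate, then ring B and a seven-membered lactone in one cycloaddition; methanolysis and C5=C6 hydrogenation give the common decalin.
4. The common decalin feeds both halves (C15 reduced to methyl for unit A, kept for unit B). Each C11 allylic bromide is etherified with an isocitrate from a syn-aldol with methyl glyoxylate, the halves are esterified at C15, one palladium/formate step makes both exocyclic methylenes, and the tert-butyl esters go last.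
5. Stereochemistry: C4 from a valine-enamine methylation; C10 from C4 through the tether; C5 from hydroxyl-directed hydrogenation; C9 (both halves) from palladium hydride delivery anti to the C10 methyl; the four isocitrate centres from an (R)-benzyloxazolidinone aldol, retained because the ethers are formed at C11 and not at the carbinol carbon.

Key step: step 10

Remark on names: decalin locants follow the drimane skeleton (ring A = C1–C5, C10; ring B = C5–C10; C11 on C9; C12 on C8). C15 is the oxygen-bearing carbon on C4 (α), the other C4 substituent being a β-methyl. Unit A is the half with two methyls on C4; unit B keeps C15–O.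

Assumption: the lithio-enamine of L-valine tert-butyl ester is taken to be methylated, with HMPA as ligand in toluene, on the face that leads to the (R)-keto ester 6. If the sense proved opposite, the same enamine with THF as ligand (or the D-valine enamine) would be used with no other change.

**Ring A and the dienyl ynoate**

Step 1
Reactants: 1 ethyl 2-oxocyclohexane-1-carboxylate; 2 L-valine tert-butyl ester
Product: 3 ethyl 2-{[(2S)-1-tert-butoxy-3-methyl-1-oxobutan-2-yl]amino}cyclohex-1-ene-1-carboxylate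
Conditions: BF3·OEt2 (cat.), benzene, reflux, Dean–Stark
Reagents that add atoms: none
Why: Condensation of a β-keto ester with a primary amine gives the conjugated enamino ester (enamine formation), driven by azeotropic removal of water.

Step 2
Reactants: 3 chiral enamino ester
Product: 6 ethyl (1R)-1-methyl-2-oxocyclohexane-1-carboxylate, via lithium aza-enolate 4 (not isolated), via methylated ketimine 5 (not isolated)
Conditions: LiN(i-Pr)2, HMPA (1 equiv), PhMe, −78 °C; MeI, −78 °C; then 1 M aq. HCl, 0 °C → rt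
Reagents that add atoms: iodomethane, CI; water, O
Why: Auxiliary-controlled alkylation of a chelated lithio-enamine, in which lithium is held by nitrogen and the ester carbonyls and the isopropyl group screens one face, should set the quaternary C4 centre, and mild acid hydrolysis of the ketimine returns the amino ester.

Step 3
Reactants: 6 ethyl (1R)-1-methyl-2-oxocyclohexane-1-carboxylate
Product: 8 ethyl (1R,3RS)-1,3-dimethyl-2-oxocyclohexane-1-carboxylate, via lithium enolate 7 (not isolated)
Conditions: LiN(i-Pr)2, THF, −78 °C; MeI, −78 → −20 °C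
Reagents that add atoms: iodomethane, CI
Why: Kinetic ketone enolate alkylation can only occur at the future C10 because C4 is quaternary, and the new centre is irrelevant since it becomes sp2 in step 4.

Step 4
Reactants: 8 ethyl (1R,3RS)-1,3-dimethyl-2-oxocyclohexane-1-carboxylate
Product: 10 ethyl (1R)-1,3-dimethyl-2-{[(trifluoromethyl)sulfonyl]oxy}cyclohex-2-ene-1-carboxylate, via potassium enolate 9 (not isolated)
Conditions: KN(SiMe3)2, THF, −78 °C; PhNTf2, −78 → 0 °C
Reagents that add atoms: N-phenylbis(trifluoromethanesulfonimide), O=S(=O)(N(c1ccccc1)S(=O)(=O)C(F)(F)F)C(F)(F)F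
Why: Enol triflate formation by O-sulfonylation of the only possible (tetrasubstituted) enolate, as known for 2,2,6-trisubstituted cyclohexanones.

Step 5
Reactants: 10 enol triflate
Product: 11 ethyl (1R)-2-ethenyl-1,3-dimethylcyclohex-2-ene-1-carboxylate
Conditions: CH2=CHSnBu3, Pd(PPh3)4 (5 mol %), LiCl (3 equiv), THF, reflux
Reagents that add atoms: tributyl(vinyl)stannane, C=C[Sn](CCCC)(CCCC)CCCC
Why: Stille cross-coupling of an enol triflate with a vinylstannane, precedented for hindered 2,6,6-trisubstituted cyclohexenyl triflates, installs C6=C7 without touching C4.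

Step 6
Reactants: 11 dienyl ester
Product: 12 [(1R)-2-ethenyl-1,3-dimethylcyclohex-2-en-1-yl]methanol
Conditions: LiAlH4, Et2O, 0 °C → rt; H2O/NaOH work-up
Reagents that add atoms: none
Why: Hydride reduction of the ester gives the neopentyl alcohol C15–OH and leaves the diene alone.

Step 7
Reactants: 13 prop-2-yn-1-ol
Product: 14 tert-butyl(diphenyl)(prop-2-yn-1-yloxy)silane
Conditions: t-BuPh2SiCl, imidazole, CH2Cl2, 0 °C → rt
Reagents that add atoms: tert-butyl(chloro)diphenylsilane, CC(C)(C)[Si](Cl)(c1ccccc1)c1ccccc1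
Why: Standard silylation of a primary alcohol; the TBDPS ether is chosen to outlast methoxide, hydrides and the later removal of a triethylsilyl ether.

Step 8
Reactants: 14 silyl propargyl ether
Product: 17 4-[(tert-butyldiphenylsilyl)oxy]but-2-ynoic acid, via lithium acetylide 15 (not isolated), via lithium ynoate 16 (not isolated)
Conditions: n-BuLi, THF, −78 °C; CO2 (g), −78 → 0 °C; cold 1 M HCl to pH 3
Reagents that add atoms: carbon dioxide, O=C=O
Why: Acetylide carboxylation gives the ynoic acid that carries C11, C9, C8 and C12.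

Step 9
Reactants: 12 dienyl alcohol; 17 ynoic acid
Product: 18 [(1R)-2-ethenyl-1,3-dimethylcyclohex-2-en-1-yl]methyl 4-[(tert-butyldiphenylsilyl)oxy]but-2-ynoate
Conditions: DCC, DMAP (5 mol %), CH2Cl2, −20 → 0 °C
Reagents that add atoms: none
Why: Steglich esterification at low temperature with little DMAP joins the neopentyl alcohol to the ynoic acid without conjugate addition to the ynoate.

**Key cycloaddition and the common decalin**

Step 10
Reactants: 18 dienyl ynoate
Product: 19 (4R,10S)-12-[(tert-butyldiphenylsilyl)oxy]drima-5,8-dien-11,15-olide (bridged tricyclic lactone)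
Conditions: PhMe (0.01 M), BHT (cat.), 150 °C, sealed tube
Reagents that add atoms: none
Why: Proposed new method: a concerted thermal [4+2] cycloaddition in which the electron-poor ynoate (C9≡C8, carbonyl C11) adds across the electron-rich diene C10=C5–C6=C7 to form C9–C10 and C7–C8; the closest known reactions are the type 2 intramolecular Diels–Alder reaction of 2-tethered dienes, which gives bridgehead alkenes, and the intermolecular addition of acetylenic esters to 1-vinyl-2,6,6-trimethylcyclohexene, while a type 2 closure onto a fully substituted diene terminus is without direct precedent. Ring B (C5–C10) closes as the six-membered cycloadduct ring through both new σ-bonds, and the seven-membered lactone (C4, C15, O, C11, C9, C10, C5) closes through the C9–C10 bond alone, as the four-atom bridge of a bicyclo[4.3.1]decadiene whose bridgehead C5=C6 alkene is trans only within a nine-membered ring and should therefore be isolable. The one new stereocentre, quaternary C10, is controlled by C4: only the conformer with C15 axial lets the tether reach, so C9 is delivered to the C15 face and the C10 methyl ends cis to the C4 methyl. Regiochemistry is enforced by the tether, which can span C5 to C9 only if C9 bonds to the near terminus C10, and the electronic preference of the ynoate (β-carbon to unsubstituted C7) points the same way. The step needs intramolecular reaction to win over bimolecular addition and thermal diene isomerisation, which high dilution, the activated alkyne and a radical inhibitor are meant to secure.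

Step 11
Reactants: 19 bridged lactone
Product: 20 methyl (4R,10S)-12-[(tert-butyldiphenylsilyl)oxy]-15-hydroxydrima-5,8-dien-11-oate
Conditions: NaOMe (0.2 equiv), MeOH/THF, 0 °C
Reagents that add atoms: methanol, CO
Why: Base-catalysed transesterification of the lactone, driven by relief of bridgehead-alkene strain, frees C15–OH, stores C11 as the methyl enoate and lets ring A flip so that the C4 and C10 methyls become axial.

Step 12
Reactants: 20 dienyl hydroxy ester
Product: 21 methyl (4R,5R,10S)-12-[(tert-butyldiphenylsilyl)oxy]-15-hydroxydrim-8-en-11-oate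
Conditions: H2 (1 atm), [Ir(cod)(PCy3)(py)]PF6 (5 mol %), CH2Cl2, rt
Reagents that add atoms: none
Why: Hydroxyl-directed homogeneous hydrogenation, with C15–OH binding iridium on the α-face that the two axial methyls also leave open, should place C5–H trans to the C10 methyl (trans-decalin) while the hindered tetrasubstituted enoate is not reduced.

**Unit A decalin**

Step 13
Reactants: 21 common decalin
Product: 22 methyl (4R,5R,10S)-12-[(tert-butyldiphenylsilyl)oxy]-15-{[(trifluoromethyl)sulfonyl]oxy}drim-8-en-11-oate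
Conditions: Tf2O, pyridine, CH2Cl2, −78 → 0 °C
Reagents that add atoms: trifluoromethanesulfonic anhydride, O=S(=O)(OS(=O)(=O)C(F)(F)F)C(F)(F)F
Why: Sulfonylation of the primary neopentyl alcohol activates C15 for hydride displacement.

Step 14
Reactants: 22 neopentyl triflate
Product: 23 (5S,10S)-12-[(tert-butyldiphenylsilyl)oxy]drim-8-en-11-ol
Conditions: LiEt3BH (4 equiv), THF, 0 °C → rt
Reagents that add atoms: none
Why: LiEt3BH is a strong SN2 hydride donor that should reduce the primary triflate to the second C4 methyl of unit A (reductive deoxygenation) and, in the same operation, reduce the hindered enoate 1,2 to the C11 allylic alcohol.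

Step 15
Reactants: 23 allylic alcohol
Product: 24 (5S,10S)-11-bromo-12-[(tert-butyldiphenylsilyl)oxy]drim-8-ene
Conditions: CBr4, PPh3, 2,6-lutidine, CH2Cl2, 0 °C
Reagents that add atoms: carbon tetrabromide, BrC(Br)(Br)Br
Why: The Appel reaction converts the primary allylic alcohol into the bromide under neutral conditions, the primary bromide on the tetrasubstituted alkene being the stable allylic isomer.

**Isocitrate pieces**

Step 16
Reactants: 25 (4R)-4-benzyl-1,3-oxazolidin-2-one; 26 4-tert-butoxy-4-oxobutanoic acid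
Product: 28 tert-butyl 4-[(4R)-4-benzyl-2-oxo-1,3-oxazolidin-3-yl]-4-oxobutanoate, via mixed pivalic anhydride 27 (not isolated)
Conditions: t-BuCOCl, Et3N, THF, −20 °C; then 25, LiCl, −20 °C → rt
Reagents that add atoms: none
Why: N-acylation of the oxazolidinone through a mixed pivalic anhydride, which is attacked at the less hindered succinyl carbonyl.

Step 17
Reactants: 28 succinyl imide; 29 methyl glyoxylate (freshly distilled)
Product: 32 tert-butyl (3R,4R)-3-[(4R)-4-benzyl-2-oxo-1,3-oxazolidine-3-carbonyl]-4-hydroxy-5-methoxy-5-oxopentanoate, via boron enolate 30 (not isolated), via boron aldolate 31 (not isolated)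
Conditions: Bu2BOTf, i-Pr2NEt, CH2Cl2, −78 → 0 °C; 29, −78 → 0 °C; pH 7 buffer, MeOH, H2O2, 0 °C
Reagents that add atoms: none
Why: In the Evans syn-aldol reaction the (Z)-boron enolate of the imide (only the imide α-CH2 is enolised) adds to the aldehyde through a closed chair transition state on the face away from the benzyl group, which sets both isocitrate centres as (R,R).

Step 18
Reactants: 32 aldol adduct
Product: 33 3-tert-butyl 1,2-dimethyl (1R,2R)-1-hydroxypropane-1,2,3-tricarboxylate
Conditions: NaOMe (1.1 equiv), MeOH, −20 °C, 15 min; AcOH quench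
Reagents that add atoms: sodium methoxide, [Na+].[O-]C
Why: Methoxide transesterification of the N-acyloxazolidinone removes the auxiliary at low temperature, the free alkoxide guarding against β-elimination and the tert-butyl ester against lactonisation.

**Unit A acid**

Step 19
Reactants: 24 allylic bromide of unit A; 32 aldol adduct (2.5 equiv)
Product: 34 tert-butyl (3R,4R)-3-[(4R)-4-benzyl-2-oxo-1,3-oxazolidine-3-carbonyl]-4-({(5S,10S)-12-[(tert-butyldiphenylsilyl)oxy]drim-8-en-11-yl}oxy)-5-methoxy-5-oxopentanoate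
Conditions: Ag2O (2 equiv), 4 Å MS, CH2Cl2, rt, dark
Reagents that add atoms: none
Why: Silver oxide-mediated Williamson-type O-alkylation of an α-hydroxy ester with an allylic bromide forms the ether at primary C11, so the carbinol configuration is retained, under conditions too mild for retro-aldol or epimerisation.

Step 20
Reactants: 34 ether imide
Product: 36 (2R,3R)-2-(2-tert-butoxy-2-oxoethyl)-3-({(5S,10S)-12-[(tert-butyldiphenylsilyl)oxy]drim-8-en-11-yl}oxy)-4-methoxy-4-oxobutanoic acid, via peroxy acid 35 (not isolated)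
Conditions: LiOH, H2O2, THF/H2O, 0 °C; aq. Na2SO3; HCl to pH 3
Reagents that add atoms: hydrogen peroxide, OO
Why: Hydroperoxide cleavage of the imide is selective for the exocyclic carbonyl over the methyl and tert-butyl esters, and sulfite reduces the peroxy acid to the free acid of unit A.

**Unit B alcohol**

Step 21
Reactants: 21 common decalin
Product: 37 methyl (4R,5R,10S)-12-[(tert-butyldiphenylsilyl)oxy]-15-[(triethylsilyl)oxy]drim-8-en-11-oate
Conditions: Et3SiCl, imidazole, DMAP (cat.), CH2Cl2, rt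
Reagents that add atoms: chlorotriethylsilane, CC[Si](Cl)(CC)CC
Why: Silylation masks C15–OH with a group that can later be removed in the presence of the TBDPS ether.

Step 22
Reactants: 37 silyl ether ester
Product: 38 (4R,5R,10S)-12-[(tert-butyldiphenylsilyl)oxy]-15-[(triethylsilyl)oxy]drim-8-en-11-ol
Conditions: i-Bu2AlH (2.5 equiv), CH2Cl2, −78 → −20 °C; aq. sodium potassium tartrate
Reagents that add atoms: none
Why: 1,2-Reduction of the hindered enoate by the aluminium hydride gives the primary allylic alcohol at C11 and leaves both silyl ethers.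

Step 23
Reactants: 38 allylic alcohol
Product: 39 (4R,5R,10S)-11-bromo-12-[(tert-butyldiphenylsilyl)oxy]-15-[(triethylsilyl)oxy]drim-8-ene
Conditions: CBr4, PPh3, 2,6-lutidine, CH2Cl2, −20 → 0 °C
Reagents that add atoms: carbon tetrabromide, BrC(Br)(Br)Br
Why: Appel reaction as in step 15, buffered with lutidine so that the triethylsilyl ether survives.

Step 24
Reactants: 39 allylic bromide of unit B; 33 hydroxy triester (2.5 equiv)
Product: 40 3-tert-butyl 1,2-dimethyl (1R,2R)-1-({(4R,5R,10S)-12-[(tert-butyldiphenylsilyl)oxy]-15-[(triethylsilyl)oxy]drim-8-en-11-yl}oxy)propane-1,2,3-tricarboxylate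
Conditions: Ag2O (2 equiv), 4 Å MS, CH2Cl2, rt, dark
Reagents that add atoms: none
Why: The same silver oxide-mediated O-alkylation as in step 19, here with the less hindered hydroxy triester, forms the C11–O ether with retention at the carbinol carbon.

Step 25
Reactants: 40 triethylsilyl ether
Product: 41 3-tert-butyl 1,2-dimethyl (1R,2R)-1-({(4R,5R,10S)-12-[(tert-butyldiphenylsilyl)oxy]-15-hydroxydrim-8-en-11-yl}oxy)propane-1,2,3-tricarboxylate
Conditions: PPTS (cat.), MeOH/CH2Cl2, 0 °C → rt
Reagents that add atoms: none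
Why: Acid-catalysed methanolysis cleaves the triethylsilyl ether far faster than the primary TBDPS ether and does not touch the tert-butyl ester.

**Union and end game**

Step 26
Reactants: 36 unit A acid; 41 unit B alcohol
Product: 42 C15 ester of 41 with acid 36 (both C12–OTBDPS, both C8=C9)
Conditions: EDC·HCl, DMAP (0.2 equiv), CH2Cl2, 0 °C → rt
Reagents that add atoms: none
Why: Steglich esterification of the primary C15–OH joins the halves, the low temperature and little DMAP limiting epimerisation or β-alkoxy elimination at the α-branched acid.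

Step 27
Reactants: 42 bis(silyl ether)
Product: 43 the corresponding bis(C12 allylic alcohol)
Conditions: Bu4NF, AcOH (1:1), THF, 0 °C → rt
Reagents that add atoms: none
Why: Fluoride cleavage of both primary TBDPS ethers, buffered with acetic acid so that the β-alkoxy esters are not exposed to base.

Step 28
Reactants: 43 diol
Product: 44 the corresponding bis(C12 formate)
Conditions: HCO2H, DCC, DMAP (cat.), CH2Cl2, 0 °C
Reagents that add atoms: formic acid, O=CO
Why: Carbodiimide formylation of the two primary allylic alcohols provides the allylic formates for the palladium step.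

Step 29
Reactants: 44 bis(allylic formate)
Product: 45 di-tert-butyl ester of the target (C9–H α and C8=C12 in both halves)
Conditions: Pd(OAc)2 (10 mol %), PBu3 (10 mol %), THF, 40 °C, degassed
Reagents that add atoms: none
Why: In the Tsuji hydrogenolysis of allylic formates, zerovalent palladium ionises each C12 formate on the face away from the axial C10 methyl, and loss of CO2 followed by hydride transfer to the more substituted terminus C9 from the palladium side should give C9–H α with the C8=C12 methylene, the C11 ether being too poor a leaving group to ionise.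

Step 30
Reactants: 45 di-tert-butyl ester
Product: 47 CNP0139922.3 (target diacid), via bis(trimethylsilyl) ester 46 (not isolated)
Conditions: Me3SiOTf, 2,6-lutidine, CH2Cl2, 0 °C; then pH 4 aqueous buffer
Reagents that add atoms: none
Why: Silyl triflate-mediated cleavage of tert-butyl esters proceeds by loss of isobutene to silyl esters under buffered, non-protic conditions that should not protonate the exocyclic methylenes, and aqueous work-up frees the two acids while the methyl esters and the C15 ester stay.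

**Compound list**

1 | ethyl 2-oxocyclohexane-1-carboxylate | CCOC(=O)C1CCCCC1=O | starting material
2 | L-valine tert-butyl ester | CC(C)[C@H](N)C(=O)OC(C)(C)C | starting material
3 | ethyl 2-{[(2S)-1-tert-butoxy-3-methyl-1-oxobutan-2-yl]amino}cyclohex-1-ene-1-carboxylate | CCOC(=O)C1=C(N[C@@H](C(C)C)C(=O)OC(C)(C)C)CCCC1 | intermediate
4 | N-lithio derivative (aza-enolate) of 3 | CCOC(=O)C1=C(N([Li])[C@@H](C(C)C)C(=O)OC(C)(C)C)CCCC1 | intermediate
5 | ethyl (1R)-2-{[(2S)-1-tert-butoxy-3-methyl-1-oxobutan-2-yl]imino}-1-methylcyclohexane-1-carboxylate | CCOC(=O)[C@]1(C)CCCCC1=N[C@@H](C(C)C)C(=O)OC(C)(C)C | intermediate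
6 | ethyl (1R)-1-methyl-2-oxocyclohexane-1-carboxylate | CCOC(=O)[C@]1(C)CCCCC1=O | intermediate
7 | lithium (6R)-6-(ethoxycarbonyl)-6-methylcyclohex-1-en-1-olate | CCOC(=O)[C@]1(C)CCCC=C1O[Li] | intermediate
8 | ethyl (1R,3RS)-1,3-dimethyl-2-oxocyclohexane-1-carboxylate | CCOC(=O)[C@]1(C)CCCC(C)C1=O | intermediate
9 | potassium (6R)-6-(ethoxycarbonyl)-2,6-dimethylcyclohex-1-en-1-olate | CCOC(=O)[C@]1(C)CCCC(C)=C1O[K] | intermediate
10 | ethyl (1R)-1,3-dimethyl-2-{[(trifluoromethyl)sulfonyl]oxy}cyclohex-2-ene-1-carboxylate | CCOC(=O)[C@]1(C)CCCC(C)=C1OS(=O)(=O)C(F)(F)F | intermediate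
11 | ethyl (1R)-2-ethenyl-1,3-dimethylcyclohex-2-ene-1-carboxylate | CCOC(=O)[C@]1(C)CCCC(C)=C1C=C | intermediate
12 | [(1R)-2-ethenyl-1,3-dimethylcyclohex-2-en-1-yl]methanol | OC[C@]1(C)CCCC(C)=C1C=C | intermediate
13 | prop-2-yn-1-ol | C#CCO | starting material
14 | tert-butyl(diphenyl)(prop-2-yn-1-yloxy)silane | C#CCO[Si](c1ccccc1)(c2ccccc2)C(C)(C)C | intermediate
15 | lithium acetylide of 14 | [Li]C#CCO[Si](c1ccccc1)(c2ccccc2)C(C)(C)C | intermediate
16 | lithium 4-[(tert-butyldiphenylsilyl)oxy]but-2-ynoate | [Li]OC(=O)C#CCO[Si](c1ccccc1)(c2ccccc2)C(C)(C)C | intermediate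
17 | 4-[(tert-butyldiphenylsilyl)oxy]but-2-ynoic acid | OC(=O)C#CCO[Si](c1ccccc1)(c2ccccc2)C(C)(C)C | intermediate
18 | [(1R)-2-ethenyl-1,3-dimethylcyclohex-2-en-1-yl]methyl 4-[(tert-butyldiphenylsilyl)oxy]but-2-ynoate | C=CC1=C(C)CCC[C@@]1(C)COC(=O)C#CCO[Si](c2ccccc2)(c3ccccc3)C(C)(C)C | intermediate
19 | (4R,10S)-12-[(tert-butyldiphenylsilyl)oxy]drima-5,8-dien-11,15-olide (seven-membered lactone from C11 on C9 to O–C15) | C[C@@]12CCC[C@@]3(C)COC(=O)C1=C(CO[Si](c4ccccc4)(c5ccccc5)C(C)(C)C)CC=C23 | intermediate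
20 | methyl (4R,10S)-12-[(tert-butyldiphenylsilyl)oxy]-15-hydroxydrima-5,8-dien-11-oate | OC[C@]1(C)CCC[C@]2(C)C(C(=O)OC)=C(CO[Si](c3ccccc3)(c4ccccc4)C(C)(C)C)CC=C12 | intermediate
21 | methyl (4R,5R,10S)-12-[(tert-butyldiphenylsilyl)oxy]-15-hydroxydrim-8-en-11-oate | OC[C@]1(C)CCC[C@]2(C)C(C(=O)OC)=C(CO[Si](c3ccccc3)(c4ccccc4)C(C)(C)C)CC[C@@H]12 | intermediate
22 | methyl (4R,5R,10S)-12-[(tert-butyldiphenylsilyl)oxy]-15-{[(trifluoromethyl)sulfonyl]oxy}drim-8-en-11-oate | O=S(=O)(OC[C@]1(C)CCC[C@]2(C)C(C(=O)OC)=C(CO[Si](c3ccccc3)(c4ccccc4)C(C)(C)C)CC[C@@H]12)C(F)(F)F | intermediate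
23 | (5S,10S)-12-[(tert-butyldiphenylsilyl)oxy]drim-8-en-11-ol | CC1(C)CCC[C@]2(C)C(CO)=C(CO[Si](c3ccccc3)(c4ccccc4)C(C)(C)C)CC[C@@H]12 | intermediate
24 | (5S,10S)-11-bromo-12-[(tert-butyldiphenylsilyl)oxy]drim-8-ene | CC1(C)CCC[C@]2(C)C(CBr)=C(CO[Si](c3ccccc3)(c4ccccc4)C(C)(C)C)CC[C@@H]12 | intermediate
25 | (4R)-4-benzyl-1,3-oxazolidin-2-one | O=C1OC[C@@H](Cc2ccccc2)N1 | starting material
26 | 4-tert-butoxy-4-oxobutanoic acid (mono-tert-butyl succinate) | OC(=O)CCC(=O)OC(C)(C)C | starting material
27 | 4-tert-butoxy-4-oxobutanoic 2,2-dimethylpropanoic anhydride | CC(C)(C)C(=O)OC(=O)CCC(=O)OC(C)(C)C | intermediate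
28 | tert-butyl 4-[(4R)-4-benzyl-2-oxo-1,3-oxazolidin-3-yl]-4-oxobutanoate | O=C1OC[C@@H](Cc2ccccc2)N1C(=O)CCC(=O)OC(C)(C)C | intermediate
29 | methyl glyoxylate | COC(=O)C=O | starting material
30 | (Z)-dibutylboron enolate of 28 | CCCCB(CCCC)O/C(=C\CC(=O)OC(C)(C)C)N1[C@H](Cc2ccccc2)COC1=O | intermediate
31 | dibutylboron aldolate of 32 | O=C1OC[C@@H](Cc2ccccc2)N1C(=O)[C@H](CC(=O)OC(C)(C)C)[C@@H](OB(CCCC)CCCC)C(=O)OC | intermediate
32 | tert-butyl (3R,4R)-3-[(4R)-4-benzyl-2-oxo-1,3-oxazolidine-3-carbonyl]-4-hydroxy-5-methoxy-5-oxopentanoate | O=C1OC[C@@H](Cc2ccccc2)N1C(=O)[C@H](CC(=O)OC(C)(C)C)[C@@H](O)C(=O)OC | intermediate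
33 | 3-tert-butyl 1,2-dimethyl (1R,2R)-1-hydroxypropane-1,2,3-tricarboxylate | O[C@@H](C(=O)OC)[C@@H](CC(=O)OC(C)(C)C)C(=O)OC | intermediate
34 | tert-butyl (3R,4R)-3-[(4R)-4-benzyl-2-oxo-1,3-oxazolidine-3-carbonyl]-4-({(5S,10S)-12-[(tert-butyldiphenylsilyl)oxy]drim-8-en-11-yl}oxy)-5-methoxy-5-oxopentanoate | CC1(C)CCC[C@]2(C)C(CO[C@@H](C(=O)OC)[C@@H](CC(=O)OC(C)(C)C)C(=O)N3C(=O)OC[C@H]3Cc4ccccc4)=C(CO[Si](c5ccccc5)(c6ccccc6)C(C)(C)C)CC[C@@H]12 | intermediate
35 | peroxy acid corresponding to 36 | CC1(C)CCC[C@]2(C)C(CO[C@@H](C(=O)OC)[C@@H](CC(=O)OC(C)(C)C)C(=O)OO)=C(CO[Si](c3ccccc3)(c4ccccc4)C(C)(C)C)CC[C@@H]12 | intermediate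
36 | (2R,3R)-2-(2-tert-butoxy-2-oxoethyl)-3-({(5S,10S)-12-[(tert-butyldiphenylsilyl)oxy]drim-8-en-11-yl}oxy)-4-methoxy-4-oxobutanoic acid (unit A acid) | CC1(C)CCC[C@]2(C)C(CO[C@@H](C(=O)OC)[C@@H](CC(=O)OC(C)(C)C)C(=O)O)=C(CO[Si](c3ccccc3)(c4ccccc4)C(C)(C)C)CC[C@@H]12 | intermediate
37 | methyl (4R,5R,10S)-12-[(tert-butyldiphenylsilyl)oxy]-15-[(triethylsilyl)oxy]drim-8-en-11-oate | CC[Si](CC)(CC)OC[C@]1(C)CCC[C@]2(C)C(C(=O)OC)=C(CO[Si](c3ccccc3)(c4ccccc4)C(C)(C)C)CC[C@@H]12 | intermediate
38 | (4R,5R,10S)-12-[(tert-butyldiphenylsilyl)oxy]-15-[(triethylsilyl)oxy]drim-8-en-11-ol | CC[Si](CC)(CC)OC[C@]1(C)CCC[C@]2(C)C(CO)=C(CO[Si](c3ccccc3)(c4ccccc4)C(C)(C)C)CC[C@@H]12 | intermediate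
39 | (4R,5R,10S)-11-bromo-12-[(tert-butyldiphenylsilyl)oxy]-15-[(triethylsilyl)oxy]drim-8-ene | CC[Si](CC)(CC)OC[C@]1(C)CCC[C@]2(C)C(CBr)=C(CO[Si](c3ccccc3)(c4ccccc4)C(C)(C)C)CC[C@@H]12 | intermediate
40 | 3-tert-butyl 1,2-dimethyl (1R,2R)-1-({(4R,5R,10S)-12-[(tert-butyldiphenylsilyl)oxy]-15-[(triethylsilyl)oxy]drim-8-en-11-yl}oxy)propane-1,2,3-tricarboxylate | CC[Si](CC)(CC)OC[C@]1(C)CCC[C@]2(C)C(CO[C@@H](C(=O)OC)[C@@H](CC(=O)OC(C)(C)C)C(=O)OC)=C(CO[Si](c3ccccc3)(c4ccccc4)C(C)(C)C)CC[C@@H]12 | intermediate
41 | 3-tert-butyl 1,2-dimethyl (1R,2R)-1-({(4R,5R,10S)-12-[(tert-butyldiphenylsilyl)oxy]-15-hydroxydrim-8-en-11-yl}oxy)propane-1,2,3-tricarboxylate (unit B alcohol) | OC[C@]1(C)CCC[C@]2(C)C(CO[C@@H](C(=O)OC)[C@@H](CC(=O)OC(C)(C)C)C(=O)OC)=C(CO[Si](c3ccccc3)(c4ccccc4)C(C)(C)C)CC[C@@H]12 | intermediate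
42 | ester of the C15 hydroxyl of 41 with acid 36 (both halves C8=C9 and C12–OTBDPS) | CC1(C)CCC[C@]2(C)C(CO[C@@H](C(=O)OC)[C@@H](CC(=O)OC(C)(C)C)C(=O)OC[C@]3(C)CCC[C@]4(C)C(CO[C@@H](C(=O)OC)[C@@H](CC(=O)OC(C)(C)C)C(=O)OC)=C(CO[Si](c5ccccc5)(c6ccccc6)C(C)(C)C)CC[C@@H]34)=C(CO[Si](c5ccccc5)(c6ccccc6)C(C)(C)C)CC[C@@H]12 | intermediate
43 | bis(12-hydroxy) compound from 42 | CC1(C)CCC[C@]2(C)C(CO[C@@H](C(=O)OC)[C@@H](CC(=O)OC(C)(C)C)C(=O)OC[C@]3(C)CCC[C@]4(C)C(CO[C@@H](C(=O)OC)[C@@H](CC(=O)OC(C)(C)C)C(=O)OC)=C(CO)CC[C@@H]34)=C(CO)CC[C@@H]12 | intermediate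
44 | bis(12-formyloxy) compound from 43 | CC1(C)CCC[C@]2(C)C(CO[C@@H](C(=O)OC)[C@@H](CC(=O)OC(C)(C)C)C(=O)OC[C@]3(C)CCC[C@]4(C)C(CO[C@@H](C(=O)OC)[C@@H](CC(=O)OC(C)(C)C)C(=O)OC)=C(COC=O)CC[C@@H]34)=C(COC=O)CC[C@@H]12 | intermediate
45 | di-tert-butyl ester of the target (9α-H and 8(12)-methylene in both halves) | C=C1CC[C@H]2C(C)(C)CCC[C@]2(C)[C@H]1CO[C@@H](C(=O)OC)[C@@H](CC(=O)OC(C)(C)C)C(=O)OC[C@]1(C)CCC[C@]2(C)[C@@H](CO[C@@H](C(=O)OC)[C@@H](CC(=O)OC(C)(C)C)C(=O)OC)C(=C)CC[C@@H]12 | intermediate
46 | bis(trimethylsilyl) ester of the target | C=C1CC[C@H]2C(C)(C)CCC[C@]2(C)[C@H]1CO[C@@H](C(=O)OC)[C@@H](CC(=O)O[Si](C)(C)C)C(=O)OC[C@]1(C)CCC[C@]2(C)[C@@H](CO[C@@H](C(=O)OC)[C@@H](CC(=O)O[Si](C)(C)C)C(=O)OC)C(=C)CC[C@@H]12 | intermediate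
47 | CNP0139922.3 | C=C1CC[C@H]2C(C)(C)CCC[C@]2(C)[C@H]1CO[C@@H](C(=O)OC)[C@@H](CC(=O)O)C(=O)OC[C@]1(C)CCC[C@]2(C)[C@@H](CO[C@@H](C(=O)OC)[C@@H](CC(=O)O)C(=O)OC)C(=C)CC[C@@H]12 | target

**Count**

Total steps: 30. Longest linear sequence: 20 steps (steps 1–6, 9–15, 19, 20, 26–30 from compound 1; the path through unit B is equally long).

**Steps most likely to fail**

1. Step 10 (the proposed new method). The ester tether has to twist into the s-cis form of a seven-membered lactone while the hindered diene reaches its s-cis form. The cycloaddition may therefore be slower than a [1,5]-hydrogen shift of the cis-methyl diene or than bimolecular addition; activation of the ynoate by Et2AlCl at low temperature would be tried first within the same plan. Fallback with known chemistry (thermal intermolecular Diels–Alder of a 1-vinylcyclohexene with an acetylenic ester), setting out from 12 and 17 and returning at 20: alcohol 12 is silylated (Et3SiCl, imidazole) to triethyl{[(1R)-2-ethenyl-1,3-dimethylcyclohex-2-en-1-yl]methoxy}silane F1, and acid 17 is methylated (Me3SiCHN2, MeOH/PhMe) to methyl 4-[(tert-butyldiphenylsilyl)oxy]but-2-ynoate F2. Heating F1 with F2 (PhMe, 110–130 °C) should give, with the ester carbon on C10 as the electronic preference predicts, methyl (4R,10S)-12-[(tert-butyldiphenylsilyl)oxy]-15-[(triethylsilyl)oxy]drima-5,8-dien-11-oate F3. Facial selectivity at C10 is expected to be low without the tether, so the C10 epimers would be separated. PPTS in methanol then removes the triethylsilyl group of F3 and gives 20.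

2. Step 19 (step 24 is the same reaction with the less hindered triester and should be the easier of the two). Silver-assisted ionisation of the hindered allylic bromide may outrun capture by the weakly nucleophilic, crowded hydroxyl, leading to elimination to a diene or attack at tertiary C8. Fallback by reductive etherification, setting out from 23 and 32 and returning at 34: alcohol 23 is oxidised with MnO2 to (5S,10S)-12-[(tert-butyldiphenylsilyl)oxy]drim-8-en-11-al F4, and 32 is silylated (Me3SiCl, imidazole) to its trimethylsilyl ether F5. F4 and F5 are combined with Et3SiH and catalytic Me3SiOTf (CH2Cl2, −78 °C), so that the allylic oxocarbenium ion formed at C11 is reduced by the silane to ether 34. The carbinol C–O bond is never broken, so its configuration is kept.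

3. Step 29. Hydride transfer may lack regio- or facial control (hydride to C12 giving the endocyclic methyl isomer, β-hydride loss to dienes, delivery to C9 from the β-face), or the allylic C11 ether may ionise, and the reaction has to succeed at two sites of one molecule. Fallback by reductive 1,3-transposition through allylic diazenes, setting out from 43 and returning at 45: a Mitsunobu reaction of diol 43 with 2-nitrobenzenesulfonyl hydrazide (PPh3, diethyl azodicarboxylate, THF, −30 °C) gives the bis(N-allyl-N-sulfonylhydrazine) F6. On warming to room temperature it loses the sulfinic acid to give the bis(allylic diazene) F7, whose retro-ene loss of nitrogen transfers hydrogen to C9 on the face of the diazene carbon and moves each alkene to C8=C12, giving 45.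

Further compounds
F1 | step 10 | triethyl{[(1R)-2-ethenyl-1,3-dimethylcyclohex-2-en-1-yl]methoxy}silane | CC[Si](CC)(CC)OC[C@]1(C)CCCC(C)=C1C=C
F2 | step 10 | methyl 4-[(tert-butyldiphenylsilyl)oxy]but-2-ynoate | COC(=O)C#CCO[Si](c1ccccc1)(c2ccccc2)C(C)(C)C
F3 | step 10 | methyl (4R,10S)-12-[(tert-butyldiphenylsilyl)oxy]-15-[(triethylsilyl)oxy]drima-5,8-dien-11-oate | CC[Si](CC)(CC)OC[C@]1(C)CCC[C@]2(C)C(C(=O)OC)=C(CO[Si](c3ccccc3)(c4ccccc4)C(C)(C)C)CC=C12
F4 | step 19 | (5S,10S)-12-[(tert-butyldiphenylsilyl)oxy]drim-8-en-11-al | CC1(C)CCC[C@]2(C)C(C=O)=C(CO[Si](c3ccccc3)(c4ccccc4)C(C)(C)C)CC[C@@H]12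
F5 | step 19 | tert-butyl (3R,4R)-3-[(4R)-4-benzyl-2-oxo-1,3-oxazolidine-3-carbonyl]-5-methoxy-5-oxo-4-[(trimethylsilyl)oxy]pentanoate | O=C1OC[C@@H](Cc2ccccc2)N1C(=O)[C@H](CC(=O)OC(C)(C)C)[C@@H](O[Si](C)(C)C)C(=O)OC
F6 | step 29 | bis{12-[1-(2-nitrobenzenesulfonyl)hydrazin-1-yl]} analogue of 43 | CC1(C)CCC[C@]2(C)C(CO[C@@H](C(=O)OC)[C@@H](CC(=O)OC(C)(C)C)C(=O)OC[C@]3(C)CCC[C@]4(C)C(CO[C@@H](C(=O)OC)[C@@H](CC(=O)OC(C)(C)C)C(=O)OC)=C(CN(N)S(=O)(=O)c5ccccc5[N+](=O)[O-])CC[C@@H]34)=C(CN(N)S(=O)(=O)c6ccccc6[N+](=O)[O-])CC[C@@H]12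
F7 | step 29 | bis(12-diazenyl) analogue of 43 (allylic diazene) | CC1(C)CCC[C@]2(C)C(CO[C@@H](C(=O)OC)[C@@H](CC(=O)OC(C)(C)C)C(=O)OC[C@]3(C)CCC[C@]4(C)C(CO[C@@H](C(=O)OC)[C@@H](CC(=O)OC(C)(C)C)C(=O)OC)=C(CN=N)CC[C@@H]34)=C(CN=N)CC[C@@H]12
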